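**Plan**

- Numbering: ring A (the ring with the one aromatic H) carries OMe on carbon 1, H on carbon 2, OH on carbon 3, the CH2 bridge on carbon 4, OH on carbon 5 and acetyl on carbon 6; ring B (fully substituted) carries the CH2 bridge on carbon 1, OH on carbon 2, CH3 on carbon 3, OH on carbon 4, acetyl on carbon 5 and OMe on carbon 6.
- Cuts, in retrosynthetic order: the acetyl group from ring A carbon 6 (late C-acylation of a then symmetric ring A); the bond between ring B carbons 4 and 5 (ring B opened to an acyclic methyl ester); the bond between ring B carbons 2 and 3 (propanoate enolate plus an activated acid); ring B carbons 2, 1, 6 and 5 with the acetyl group are folded back into a 4-methoxy-6-methyl-2-pyranone (lactone carbonyl = ring B carbon 2); the bond from ring B carbon 1 to the bridge CH2 (reductive alkylation of the pyranone by the ring A aldehyde).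
- Enabling feature: in ring B the only methylated oxygen sits on carbon 6, between carbon 1 and the acetyl-bearing carbon 5; carbon 4, next to carbon 5, is a free phenol; carbon 3 bears a methyl. Carbon 4 can therefore be an ester carbon, carbon 5 a ketone-activated CH2 and carbon 6 a ready-made methyl enol ether, and the methyl on carbon 3 makes the Claisen fold from carbon 5 onto carbon 4 the one that aromatizes readily.
- Forward: the ring A aldehyde (steps 1 and 2) is joined to triacetic acid lactone (step 3), the oxygen of the future ring B carbon 6 is methylated on the pyranone (step 4), the ring is opened and the ketone masked (steps 5 and 6), two carbons are added at the future ring B carbon 2 (steps 7 and 8), the ketone is freed (step 9), ring B is closed (step 10), ring A is deprotected and acetylated (steps 11 and 12).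
- Stereochemistry: the target has no stereocentre; the (E) enol ether geometry that holds the two reacting chain ends cis comes from the pyranone ring, and the racemic centre of the open chain becomes an aromatic carbon.
- Chain locants: in the open-chain keto esters of steps 8 to 10, C1 to C6 become ring B carbons 4, 3, 2, 1, 6 and 5 in that order, and C7 and C8 become the acetyl group.

Key step: step 10

Remark: the open-chain keto esters made in steps 8 and 9 are racemic at C2 and the cyclohexenedione formed in step 10 is a stereoisomer mixture; all three may exist partly as enol or double-bond tautomers, which does not matter because the base of step 10 equilibrates them.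

**Route**

Step 1
Reactants: 1 2,4,6-trihydroxybenzaldehyde
Product: 2 2,6-dihydroxy-4-methoxybenzaldehyde
Conditions: Me2SO4 (1.0 equiv), K2CO3 (1.0 equiv), acetone, 0 °C to rt
Reagents that add atoms: dimethyl sulfate COS(=O)(=O)OC
Why: Williamson O-methylation under substrate control, since the 4-hydroxyl para to the formyl group is the most acidic and the only one not held in a hydrogen bond to the carbonyl oxygen, so one equivalent of base and of the hard electrophile should ether it first and any dimethyl ether is removed by chromatography.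

Step 2
Reactants: 2 2,6-dihydroxy-4-methoxybenzaldehyde
Product: 3 2,6-bis(benzyloxy)-4-methoxybenzaldehyde
Conditions: BnBr (2.5 equiv), K2CO3 (3 equiv), DMF, 60 °C
Reagents that add atoms: benzyl bromide BrCc1ccccc1
Why: Williamson etherification of the two chelated ortho-hydroxyls with excess base in a polar aprotic solvent, giving benzyl ethers that survive the alkoxide, enolate and mild-acid steps and are removed by hydrogenolysis in step 11.

Step 3
Reactants: 3 2,6-bis(benzyloxy)-4-methoxybenzaldehyde; 4 4-hydroxy-6-methyl-2H-pyran-2-one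
Product: 6 3-{[2,6-bis(benzyloxy)-4-methoxyphenyl]methyl}-4-hydroxy-6-methyl-2H-pyran-2-one, via arylidene pyrandione 5 (not isolated)
Conditions: Hantzsch ester (1.1 equiv), L-proline (20 mol %), EtOH, rt to 40 °C
Reagents that add atoms: none
Why: Organocatalytic three-component reductive alkylation, in which proline-mediated Knoevenagel condensation at C3 of the pyranone gives arylidene 5 and the Hantzsch ester reduces it by conjugate hydride transfer before a second pyranone can add, so the bridge CH2 is attached to the future ring B carbon 1 without over-alkylation.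

Step 4
Reactants: 6 3-{[2,6-bis(benzyloxy)-4-methoxyphenyl]methyl}-4-hydroxy-6-methyl-2H-pyran-2-one
Product: 7 3-{[2,6-bis(benzyloxy)-4-methoxyphenyl]methyl}-4-methoxy-6-methyl-2H-pyran-2-one
Conditions: Me2SO4 (1.5 equiv), K2CO3 (2 equiv), acetone, reflux
Reagents that add atoms: dimethyl sulfate COS(=O)(=O)OC
Why: O-Methylation of a vinylogous carboxylic acid, where C3 is blocked and the hard sulfate electrophile with K2CO3 in acetone alkylates the 4-oxygen to give the 4-methoxy-2-pyranone in preference to the isomeric 2-methoxy-4-pyranone, which fixes the methyl ether of the future ring B carbon 6.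

Step 5
Reactants: 7 3-{[2,6-bis(benzyloxy)-4-methoxyphenyl]methyl}-4-methoxy-6-methyl-2H-pyran-2-one
Product: 8 methyl (2E)-2-{[2,6-bis(benzyloxy)-4-methoxyphenyl]methyl}-3-methoxy-5-oxohex-2-enoate
Conditions: Mg(OMe)2 (3 equiv), MeOH, 50 °C; then aq. AcOH, 0 °C
Reagents that add atoms: magnesium methoxide [Mg+2].[O-]C.[O-]C
Why: Methanolysis of the enol lactone, in which methoxide adds to C2, the ring oxygen leaves as the conjugated enolate of the methyl ketone and cold protonation at the ketone α-carbon releases keto ester 8 with the ester and the CH2C(O)CH3 arm still cis as they were in the ring, hence (E).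

Step 6
Reactants: 8 methyl (2E)-2-{[2,6-bis(benzyloxy)-4-methoxyphenyl]methyl}-3-methoxy-5-oxohex-2-enoate
Product: 9 methyl (2E)-2-{[2,6-bis(benzyloxy)-4-methoxyphenyl]methyl}-3-methoxy-4-(2-methyl-1,3-dioxolan-2-yl)but-2-enoate
Conditions: (Me3SiOCH2)2 (1.5 equiv), Me3SiOTf (5 mol %), CH2Cl2, −78 to −20 °C; pyridine quench
Reagents that add atoms: 1,2-bis(trimethylsilyloxy)ethane C[Si](C)(C)OCCO[Si](C)(C)C
Why: Noyori ketalization, whose silyl triflate-catalysed exchange runs cold without liberating water or strong protic acid, so the unhindered methyl ketone is masked before its enol can close back onto the ester to return pyranone 7.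

Step 7
Reactants: 9 methyl (2E)-2-{[2,6-bis(benzyloxy)-4-methoxyphenyl]methyl}-3-methoxy-4-(2-methyl-1,3-dioxolan-2-yl)but-2-enoate
Product: 10 (2E)-2-{[2,6-bis(benzyloxy)-4-methoxyphenyl]methyl}-3-methoxy-4-(2-methyl-1,3-dioxolan-2-yl)but-2-enoic acid
Conditions: LiOH (5 equiv), THF/MeOH/H2O, 50 °C; then AcOH to pH 4–5, 0 °C
Reagents that add atoms: lithium hydroxide [Li+].[OH-]
Why: Saponification by acyl–oxygen cleavage, to which the dioxolane, the benzyl ethers and the tetrasubstituted enol ether are inert, with acidification only to pH 4–5 so that the ketal stays intact.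

Step 8
Reactants: 10 (2E)-2-{[2,6-bis(benzyloxy)-4-methoxyphenyl]methyl}-3-methoxy-4-(2-methyl-1,3-dioxolan-2-yl)but-2-enoic acid; 11 methyl propanoate
Product: 13 methyl (4E)-4-{[2,6-bis(benzyloxy)-4-methoxyphenyl]methyl}-5-methoxy-2-methyl-6-(2-methyl-1,3-dioxolan-2-yl)-3-oxohex-4-enoate, via acyl imidazolide 12 (not isolated)
Conditions: CDI (1.2 equiv), THF, rt, N2 purge; then added to 11 (3.5 equiv)/LiN(i-Pr)2 (3.5 equiv), THF, −78 to −40 °C; AcOH, −78 °C
Reagents that add atoms: none
Why: Crossed Claisen-type C-acylation of an ester lithium enolate by an acyl imidazolide, where activating the hindered vinylogous-carbonate-like acid as 12 lets acyl transfer run at −78 °C and so outpace deprotonation next to the ketal, excess enolate absorbs the imidazole N–H and the acidic product, and the new C2 centre (the future ring B carbon 3) forms as a racemate that is erased in step 10.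

Step 9
Reactants: 13 methyl (4E)-4-{[2,6-bis(benzyloxy)-4-methoxyphenyl]methyl}-5-methoxy-2-methyl-6-(2-methyl-1,3-dioxolan-2-yl)-3-oxohex-4-enoate
Product: 14 methyl (4E)-4-{[2,6-bis(benzyloxy)-4-methoxyphenyl]methyl}-5-methoxy-2-methyl-3,7-dioxooct-4-enoate
Conditions: PPTS (0.2 equiv), acetone/H2O (5:1), 45 °C
Reagents that add atoms: water O
Why: Acid-catalysed hydrolysis of the dioxolane, for which pyridinium tosylate in wet acetone is acidic enough to free an unhindered methyl ketone but should leave the vinylogous ester (the enol ether at C5), the β-keto ester and the benzyl ethers untouched, and 14 is carried on at once.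

Step 10
Reactants: 14 methyl (4E)-4-{[2,6-bis(benzyloxy)-4-methoxyphenyl]methyl}-5-methoxy-2-methyl-3,7-dioxooct-4-enoate
Product: 16 1-[3-{[2,6-bis(benzyloxy)-4-methoxyphenyl]methyl}-4,6-dihydroxy-2-methoxy-5-methylphenyl]ethan-1-one, via cyclohexenedione tautomer 15 (not isolated)
Conditions: Mg(OMe)2 (4 equiv), MeOH, reflux; then 1 M HCl, 0 °C
Reagents that add atoms: none
Why: Methoxide held on divalent magnesium equilibrates the two acidic sites of 14, C2–H of the β-keto ester and the C6 methylene (α to the C7 ketone and vinylogously α to the C3 ketone through the enol ether); only the C6 anion has a non-enolized ester within reach, so it adds to C1 and joins ring B carbons 5 and 4, methoxide leaves, and cyclohexenedione 15 tautomerizes twice to phenol 16, whose deprotonation makes the sequence irreversible. The closest known reaction type is the biomimetic Claisen (Dieckmann-type) cyclization of 3,5,7-trioxoalkanoates and ring-opened pyranones to acylphloroglucinols under Mg(OMe)2. Ring B closes in the 6-(enolexo)-exo-trig mode. No stereocentre is created in 16, because the racemic C2 of 14 and the two sp3 centres of 15 become aromatic carbons 3 and 5 of ring B. The step needs the Claisen fold to win over two aldol folds: attack of C2 on the C7 ketone would leave the methyl-bearing carbon quaternary and can only revert, while attack of the acetyl methyl C8 on C3, the one alternative that could aromatize (to a resorcinol), requires the least acidic carbanion and the least electrophilic carbonyl, a vinylogous ester that is also enolized toward C2. The (E) geometry from the pyranone keeps C3 and C6 cis on the C4=C5 bond and the oxygen on C5 is already a methyl ether, so neither geometry nor the site of O-methylation has to be settled here.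

Step 11
Reactants: 16 1-[3-{[2,6-bis(benzyloxy)-4-methoxyphenyl]methyl}-4,6-dihydroxy-2-methoxy-5-methylphenyl]ethan-1-one
Product: 17 1-{3-[(2,6-dihydroxy-4-methoxyphenyl)methyl]-4,6-dihydroxy-2-methoxy-5-methylphenyl}ethan-1-one
Conditions: H2 (1 atm), 10% Pd/C, EtOAc/MeOH, rt
Reagents that add atoms: none
Why: Catalytic hydrogenolysis of the two benzyl ethers, under which the hydrogen-bonded aryl ketone, the diarylmethane bridge and the methyl ethers are not reduced at 1 atm and room temperature.

Step 12
Reactants: 17 1-{3-[(2,6-dihydroxy-4-methoxyphenyl)methyl]-4,6-dihydroxy-2-methoxy-5-methylphenyl}ethan-1-one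
Product: 19 1-[3-[(3-acetyl-2,6-dihydroxy-4-methoxyphenyl)methyl]-4,6-dihydroxy-2-methoxy-5-methylphenyl]ethan-1-one, via ketiminium chloride 18 (not isolated)
Conditions: MeCN (5 equiv), ZnCl2 (1.5 equiv), HCl (g), Et2O/1,4-dioxane, 0 °C; then H2O, 60 °C
Reagents that add atoms: acetonitrile CC#N; water O
Why: Houben–Hoesch acylation, in which the nitrilium species from acetonitrile and HCl attacks ring A (the only ring with free positions) at its carbon 6, equivalent to its carbon 2 by the local symmetry of the 2,6-dihydroxy-4-methoxybenzyl unit, the ketiminium salt 18 resists a second acylation, and warm water hydrolyses it to the ketone.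

**Compound list**

1 | 2,4,6-trihydroxybenzaldehyde | O=Cc1c(O)cc(O)cc1O | starting material
2 | 2,6-dihydroxy-4-methoxybenzaldehyde | COc1cc(O)c(C=O)c(O)c1 | intermediate
3 | 2,6-bis(benzyloxy)-4-methoxybenzaldehyde | COc1cc(OCc2ccccc2)c(C=O)c(OCc2ccccc2)c1 | intermediate
4 | 4-hydroxy-6-methyl-2H-pyran-2-one (triacetic acid lactone) | Cc1cc(O)cc(=O)o1 | starting material
5 | 3-{[2,6-bis(benzyloxy)-4-methoxyphenyl]methylidene}-6-methyl-2H-pyran-2,4(3H)-dione (alkene geometry not defined) | CC1=CC(=O)C(=Cc2c(OCc3ccccc3)cc(OC)cc2OCc2ccccc2)C(=O)O1 | intermediate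
6 | 3-{[2,6-bis(benzyloxy)-4-methoxyphenyl]methyl}-4-hydroxy-6-methyl-2H-pyran-2-one | Cc1cc(O)c(Cc2c(OCc3ccccc3)cc(OC)cc2OCc2ccccc2)c(=O)o1 | intermediate
7 | 3-{[2,6-bis(benzyloxy)-4-methoxyphenyl]methyl}-4-methoxy-6-methyl-2H-pyran-2-one | COc1cc(C)oc(=O)c1Cc1c(OCc2ccccc2)cc(OC)cc1OCc1ccccc1 | intermediate
8 | methyl (2E)-2-{[2,6-bis(benzyloxy)-4-methoxyphenyl]methyl}-3-methoxy-5-oxohex-2-enoate | COC(=O)/C(Cc1c(OCc2ccccc2)cc(OC)cc1OCc1ccccc1)=C(/OC)CC(C)=O | intermediate
9 | methyl (2E)-2-{[2,6-bis(benzyloxy)-4-methoxyphenyl]methyl}-3-methoxy-4-(2-methyl-1,3-dioxolan-2-yl)but-2-enoate | COC(=O)/C(Cc1c(OCc2ccccc2)cc(OC)cc1OCc1ccccc1)=C(/OC)CC1(C)OCCO1 | intermediate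
10 | (2E)-2-{[2,6-bis(benzyloxy)-4-methoxyphenyl]methyl}-3-methoxy-4-(2-methyl-1,3-dioxolan-2-yl)but-2-enoic acid | OC(=O)/C(Cc1c(OCc2ccccc2)cc(OC)cc1OCc1ccccc1)=C(/OC)CC1(C)OCCO1 | intermediate
11 | methyl propanoate | CCC(=O)OC | starting material
12 | (2E)-2-{[2,6-bis(benzyloxy)-4-methoxyphenyl]methyl}-1-(1H-imidazol-1-yl)-3-methoxy-4-(2-methyl-1,3-dioxolan-2-yl)but-2-en-1-one | O=C(/C(Cc1c(OCc2ccccc2)cc(OC)cc1OCc1ccccc1)=C(/OC)CC1(C)OCCO1)n1ccnc1 | intermediate
13 | methyl (4E)-4-{[2,6-bis(benzyloxy)-4-methoxyphenyl]methyl}-5-methoxy-2-methyl-6-(2-methyl-1,3-dioxolan-2-yl)-3-oxohex-4-enoate (racemic at C2) | COC(=O)C(C)C(=O)/C(Cc1c(OCc2ccccc2)cc(OC)cc1OCc1ccccc1)=C(/OC)CC1(C)OCCO1 | intermediate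
14 | methyl (4E)-4-{[2,6-bis(benzyloxy)-4-methoxyphenyl]methyl}-5-methoxy-2-methyl-3,7-dioxooct-4-enoate (racemic at C2) | COC(=O)C(C)C(=O)/C(Cc1c(OCc2ccccc2)cc(OC)cc1OCc1ccccc1)=C(/OC)CC(C)=O | intermediate
15 | 4-acetyl-2-{[2,6-bis(benzyloxy)-4-methoxyphenyl]methyl}-3-methoxy-6-methylcyclohex-2-ene-1,5-dione (stereoisomer mixture) | CC(=O)C1C(=O)C(C)C(=O)C(Cc2c(OCc3ccccc3)cc(OC)cc2OCc2ccccc2)=C1OC | intermediate
16 | 1-[3-{[2,6-bis(benzyloxy)-4-methoxyphenyl]methyl}-4,6-dihydroxy-2-methoxy-5-methylphenyl]ethan-1-one | COc1cc(OCc2ccccc2)c(Cc2c(O)c(C)c(O)c(C(C)=O)c2OC)c(OCc2ccccc2)c1 | intermediate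
17 | 1-{3-[(2,6-dihydroxy-4-methoxyphenyl)methyl]-4,6-dihydroxy-2-methoxy-5-methylphenyl}ethan-1-one | COc1cc(O)c(Cc2c(O)c(C)c(O)c(C(C)=O)c2OC)c(O)c1 | intermediate
18 | 1-{3-[(3-acetyl-4,6-dihydroxy-2-methoxy-5-methylphenyl)methyl]-2,4-dihydroxy-6-methoxyphenyl}ethan-1-iminium chloride | COc1cc(O)c(Cc2c(O)c(C)c(O)c(C(C)=O)c2OC)c(O)c1C(C)=[NH2+].[Cl-] | intermediate
19 | 1-[3-[(3-acetyl-2,6-dihydroxy-4-methoxyphenyl)methyl]-4,6-dihydroxy-2-methoxy-5-methylphenyl]ethan-1-one (CNP0360110.0) | COc1cc(O)c(Cc2c(O)c(C)c(O)c(C(C)=O)c2OC)c(O)c1C(C)=O | target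

**Step count and risks**

Total step count: 12. Longest linear sequence: 12 steps (from 1 to 19); 4 and 11 enter as purchased materials.

Steps most likely to fail:

1. Step 8. The basic ester enolate may remove a proton from the CH2 between the enol ether and the ketal of imidazolide 12 (or open the dioxolane by β-elimination) faster than it is acylated at the hindered carbonyl, so that acid 10 is returned on work-up. The fallback moves the electrophile to the aldehyde oxidation level, replacing acyl substitution by carbonyl addition. It sets out from ester 9: i-Bu2AlH (CH2Cl2, −78 °C) should give the allylic alcohol F1, kept over base-washed glassware because 3-methoxy allylic alcohols ionize easily. MnO2 (CH2Cl2, rt) should give the enal F2. Aldol addition of the lithium enolate of 11 (LiN(i-Pr)2, THF, −78 °C) should give the β-hydroxy ester F3 as a diastereomer mixture. Dess–Martin periodinane buffered with NaHCO3 (CH2Cl2, 0 °C) should oxidize it to the β-keto ester, and the route is rejoined at 13.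

2. Step 10. The chain may misfold through the aldol mode (acetyl methyl C8 onto the C3 ketone, leading to a resorcinol) or stall in the reversible aldol of C2 onto the C7 ketone, or methoxide may cut the chain by retro-Claisen attack at the C3 or C7 carbonyl. The fallback makes the C1 acyl carbon a thioester and replaces alkoxide by amine and Lewis-acid soft enolization, so no nucleophilic base is present. It sets out from acid 10: activation with CDI as in step 8 (imidazolide 12) and acylation of the lithium enolate of S-ethyl propanethioate (LiN(i-Pr)2, THF, −78 °C) should give the ketal β-keto thioester F4. PPTS in wet acetone should free the ketone to give the open-chain thioester F5. MgBr2·OEt2 with i-Pr2NEt (CH2Cl2, rt) should then effect the same closure of C6 onto C1 with loss of ethanethiol, and the route is rejoined at 16.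

3. Step 12. Ipso-protonation of the very electron-rich ring A under HCl and ZnCl2 may cut or scramble the diarylmethane bridge, and the ring B phenols may be converted to imidates and then esters. The fallback avoids acid and uses a photochemical acyl shift. It sets out from 17: Ac2O in pyridine (rt) should give the tetraacetate F6, which is no longer acid- or air-sensitive. Irradiation (254 nm, cyclohexane, rt) should bring about a photo-Fries shift of one of the two equivalent ring A acetates to its only free ortho carbon, giving the ortho-hydroxy ketone F7 (the ring B acetates have no free ortho or para position). K2CO3 in MeOH (0 °C) should remove the remaining acetates, and the route is rejoined at 19.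

**Further compounds**

F1 | step 8 | (2E)-2-{[2,6-bis(benzyloxy)-4-methoxyphenyl]methyl}-3-methoxy-4-(2-methyl-1,3-dioxolan-2-yl)but-2-en-1-ol | OC/C(Cc1c(OCc2ccccc2)cc(OC)cc1OCc1ccccc1)=C(/OC)CC1(C)OCCO1
F2 | step 8 | (2E)-2-{[2,6-bis(benzyloxy)-4-methoxyphenyl]methyl}-3-methoxy-4-(2-methyl-1,3-dioxolan-2-yl)but-2-enal | O=C/C(Cc1c(OCc2ccccc2)cc(OC)cc1OCc1ccccc1)=C(/OC)CC1(C)OCCO1
F3 | step 8 | methyl (4E)-4-{[2,6-bis(benzyloxy)-4-methoxyphenyl]methyl}-3-hydroxy-5-methoxy-2-methyl-6-(2-methyl-1,3-dioxolan-2-yl)hex-4-enoate (diastereomer mixture) | COC(=O)C(C)C(O)/C(Cc1c(OCc2ccccc2)cc(OC)cc1OCc1ccccc1)=C(/OC)CC1(C)OCCO1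
F4 | step 10 | S-ethyl (4E)-4-{[2,6-bis(benzyloxy)-4-methoxyphenyl]methyl}-5-methoxy-2-methyl-6-(2-methyl-1,3-dioxolan-2-yl)-3-oxohex-4-enethioate (racemic at C2) | CCSC(=O)C(C)C(=O)/C(Cc1c(OCc2ccccc2)cc(OC)cc1OCc1ccccc1)=C(/OC)CC1(C)OCCO1
F5 | step 10 | S-ethyl (4E)-4-{[2,6-bis(benzyloxy)-4-methoxyphenyl]methyl}-5-methoxy-2-methyl-3,7-dioxooct-4-enethioate (racemic at C2) | CCSC(=O)C(C)C(=O)/C(Cc1c(OCc2ccccc2)cc(OC)cc1OCc1ccccc1)=C(/OC)CC(C)=O
F6 | step 12 | 2-{[3-acetyl-4,6-bis(acetyloxy)-2-methoxy-5-methylphenyl]methyl}-5-methoxy-1,3-phenylene diacetate | COc1cc(OC(C)=O)c(Cc2c(OC(C)=O)c(C)c(OC(C)=O)c(C(C)=O)c2OC)c(OC(C)=O)c1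
F7 | step 12 | 4-acetyl-2-{[3-acetyl-4,6-bis(acetyloxy)-2-methoxy-5-methylphenyl]methyl}-3-hydroxy-5-methoxyphenyl acetate | COc1cc(OC(C)=O)c(Cc2c(OC(C)=O)c(C)c(OC(C)=O)c(C(C)=O)c2OC)c(O)c1C(C)=O
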